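The data were computed for substances that don't exist, noise included.

**Out of reach.** I cannot read L at 30 h from the earlier runs, because the longest of them stops at 15.0 h, so I look for a quantity that carries over from run to run. Neither Q nor J was read, so I take c(Q) as what X and L leave of the charge.

| flask | Q | J | remark | time |
|---|---|---|---|---|
| winter | 0.10 M | 1.4 equiv | run made earlier |  |
| dusk | 0.10 M | 5 equiv | run made earlier |  |
| Monday's | 0.10 M | 1.20 equiv |  | 30 h |
| Saturday's | 0.10 M | 2.00 equiv |  | 30 h |
| Sunday's | 0.10 M | 4.00 equiv |  | 30 h |

- winter (time / h: L / %, X / %): 1.33: 0, 5.1; 2.50: 1.0, 13.9; 4.00: 0.1, 20.4; 8.00: 2.9, 28.6; 15.0: 2.6, 40.0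
- dusk (time / h: L / %, X / %): 1.33: 1.0, 25.0; 4.00: 3.2, 49.1; 8.00: 8.5, 63.1; 10.0: 13.8, 65.0; 15.0: 20.2, 68.6

(standard deviation of a reading: 1 percentage point)

- amount of L at the end, in percent of the Q charged, for each flask in turn (Monday's, Saturday's, Sunday's)

**The cheap rule.** Q and X each react with J, so if each step takes J one for one, J and the clock drop out of the ratio of the two rates, and L then follows how far Q has gone. L is the small thing, so I count X as all the Q gone and compute only the correction: L equals a factor times B, where B is minus the natural logarithm of the fraction of Q left, less the fraction of Q gone.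

**Two readings.** The winter run at 15.0 h gives 0.201, and the dusk run at 8.00 h gives 0.157 for this factor, the ratio of the rate constant of X to that of Q, or selectivity factor. They part, and I suspect the winter reading, which rests on 2.6% of L with a scatter of 1 percentage point, whereas dusk rests on 8.5%. I carry the dusk value.

**The forecast.** The forecast treats the flask as “consecutive second-order steps”, takes the ratio of the two constants near 0.2, puts Q at 49%, 29% and 7%, and gives L as 4%, 10% and 28%. Close to the first two of those Q values I read the dusk run directly: it held 3.2% of L with Q at 47.7%, and 8.5% with Q at 28.4%. Both lie a little below the forecast's first two values. For Sunday's flask my factor gives 27.1%, close to the forecast's value.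

**The flasks.** L ends at 3.49%, 8.69% and 25.4%, each lower than the forecast's value, by 0.51 points, 1.3 points and 2.6 points.

    Q + J → X + Z (k = 1.30 × 10⁻⁴ /M/s)
    J + X ⇌ L + Z (K = 1.80, k = 2.50 × 10⁻⁵ /M/s)
    J ⇌ G (K = 1.20, k = 1.70 × 10⁻⁵ /s)

Monday's flask ends with Q at 49.7%, where the carried factor gives 3.08% of L, and on Sunday's flask, with Q at 7.08%, it gives 27.0% where the flask holds 25.4%.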